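**Retrosynthetic overview**

1. The 1,3‑dioxolane (methyl‑ketal C–O–orthoester C–O–OCH) and the oxane fused to it are opened together. The orthoester carbon is the C=O carbon of a spiro‑γ‑lactone whose ring oxygen is already the third orthoester oxygen, and the ketal and OCH carbons are C‑5 and C‑4 of a 5‑oxy‑5‑methylbutenolide. The feature used is that orthoester plus acylal ketal is an isomer of "lactone C=O + γ‑hydroxybutenolide", which in turn is a 2‑silyloxyfuran plus one oxygen atom.
2. The bond between the quaternary lactone α‑carbon and the CH(CH3) carbon comes from a reductive Michael addition: hydride onto an α‑methylene spiro‑lactone, then the enolate onto (E)‑3‑ethylidene‑5‑methylfuran‑2(3H)‑one. This brings in the furan ring that later becomes the γ‑lactone.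
3. The spiro‑γ‑lactone (oxolane ring) comes from a Zn‑Barbier addition of ethyl 2‑(bromomethyl)acrylate to the ring ketone; the spiro‑δ‑lactone from formylation, acrylate Michael addition and aldehyde reduction at the α′‑carbon.
4. The cyclohexane and its one purchased stereocentre come from (R)‑carvone. A temporary 6‑oxabicyclo[3.2.1]octane ether (tertiary O onto the enone β‑carbon) relays that centre to four ring stereocentres and is later hydrolysed to the two free hydroxyls.
5. Ring order: cyclohexane (bought) → temporary ether bridge → δ‑lactone → spiro‑γ‑lactone (oxolane) → furan (future γ‑lactone) → oxane, then the 1,3‑dioxolane last, in the same operation.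

Key step: step 11

Remark: hemiketal and lactol carbons written without a stereodescriptor are rapidly interconverting epimers; DMDO is used as a freshly prepared acetone solution.

**Route**

Step 1
Reactants: 1 (R)-(−)-carvone
Product: 2 (5R)-5-(2-hydroxypropan-2-yl)-2-methylcyclohex-2-en-1-one
Conditions: 50% aq. H2SO4, 0 → 23 °C
Reagents that add atoms: water (O)
Why: Markovnikov acid‑catalysed hydration of the 1,1‑disubstituted isopropenyl alkene through the tertiary cation should leave the deactivated enone alkene and the stereocentre untouched.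

Step 2
Reactants: 2 (5R)-5-(2-hydroxypropan-2-yl)-2-methylcyclohex-2-en-1-one
Product: 3 (1R,4S,5S)-4,7,7-trimethyl-6-oxabicyclo[3.2.1]octan-3-one
Conditions: t-BuOK (0.2 equiv), t-BuOH/THF, 23 °C
Reagents that add atoms: none
Why: Intramolecular oxa‑Michael addition (5‑exo‑trig) of the tertiary alkoxide to the enone β‑carbon under thermodynamic control; the tether forces the new C–O bond cis to the side chain, and equilibrating α‑protonation should leave the methyl group equatorial, cis to the ether oxygen.

Step 3
Reactants: 3 (1R,4S,5S)-4,7,7-trimethyl-6-oxabicyclo[3.2.1]octan-3-one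
Product: 4 (1R,2Z,4S,5S)-2-(hydroxymethylidene)-4,7,7-trimethyl-6-oxabicyclo[3.2.1]octan-3-one
Conditions: LDA (1.1 equiv), THF, −78 °C; CF3CH2OCHO, −78 → 0 °C; 1 M HCl
Reagents that add atoms: 2,2,2-trifluoroethyl formate (O=COCC(F)(F)F)
Why: Kinetic deprotonation at the unhindered α′‑CH2 (the other α‑carbon is tertiary) and Claisen‑type formylation should give the 2‑formyl ketone as its hydrogen‑bonded enol, which directs all later chemistry to this carbon.

Step 4
Reactants: 4 (1R,2Z,4S,5S)-2-(hydroxymethylidene)-4,7,7-trimethyl-6-oxabicyclo[3.2.1]octan-3-one; 5 methyl acrylate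
Product: 6 methyl 3-(2-formyl-4,7,7-trimethyl-3-oxo-6-oxabicyclo[3.2.1]octan-2-yl)propanoate (formyl syn, propanoate chain anti to the O–C(CH3)2 bridge)
Conditions: DBU (0.1 equiv), MeCN, 0 → 23 °C
Reagents that add atoms: none
Why: Michael addition of the formyl‑ketone (1,3‑dicarbonyl) enolate to the acrylate; C‑alkylation on the exo face, away from the gem‑dimethyl ether bridge, should set the all‑carbon quaternary centre.

Step 5
Reactants: 6 methyl 3-(2-formyl-4,7,7-trimethyl-3-oxo-6-oxabicyclo[3.2.1]octan-2-yl)propanoate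
Product: 8 bridged keto spiro-δ-lactone, via hydroxy ester 7 (not isolated)
Conditions: NaBH4 (0.5 equiv), MeOH/CH2Cl2, −78 °C; then CSA (0.1 equiv), CH2Cl2, 23 °C
Reagents that add atoms: none
Why: Chemoselective borohydride reduction of the aldehyde beside a doubly α‑branched ketone and an ester, followed by acid‑catalysed δ‑lactonisation of the neopentyl alcohol onto the methyl ester; no stereocentre is touched.

Step 6
Reactants: 8 bridged keto spiro-δ-lactone; 9 ethyl 2-(bromomethyl)acrylate
Product: 11 bridged α-methylene spiro-γ-lactone, via zinc alkoxide 10 (not isolated)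
Conditions: Zn dust (TMSCl‑activated), THF, 50 °C; 1 M HCl work‑up
Reagents that add atoms: none
Why: Zn‑mediated Barbier (Reformatsky‑type) allylation through a six‑membered SE2′ transition state, then lactonisation of the zinc alkoxide; the ether bridge blocks the axial trajectory, so the allyl unit should enter equatorially from the opposite face and set the tertiary carbinol carbon (oxygen syn to the bridge).

Step 7
Reactants: 11 bridged α-methylene spiro-γ-lactone
Product: 12 dispiro diol (cyclohexane with CH3, OH, C(CH3)2OH, δ‑lactone OCH2 and γ‑lactone O all on one face)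
Conditions: 1 M aq. HClO4/THF (1:3), 40 °C; NaHCO3
Reagents that add atoms: water (O)
Why: Acid‑catalysed SN1 hydrolysis of the tertiary bridging ether (ionisation at O–C(CH3)2, capture by water), driven by relief of the 1,3‑diaxial compression between the bridge and the lactone oxygen; the secondary C–O bond is not broken, so its configuration is retained.

Step 8
Reactants: 12 dispiro diol
Product: 13 bis(triethylsilyl) ether of 12
Conditions: TESOTf (3 equiv), 2,6‑lutidine (5 equiv), CH2Cl2, −78 → 0 °C
Reagents that add atoms: triethylsilyl triflate (CC[Si](CC)(CC)OS(=O)(=O)C(F)(F)F)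
Why: Silyl triflate silylation should cap both the secondary and the tertiary hydroxyl, so that no O–H can quench the enolate of step 10.

Step 9
Reactants: 14 α-angelica lactone; 15 acetaldehyde
Product: 16 (E)-3-ethylidene-5-methylfuran-2(3H)-one
Conditions: Et3N (0.3 equiv), MgSO4, CH2Cl2, 0 → 23 °C; used at once
Reagents that add atoms: none
Why: Knoevenagel‑type aldol condensation at the acidic C‑3 methylene of the enol lactone (its anion is an aromatic 2‑oxidofuran); the E isomer, methyl anti to the carbonyl, is the thermodynamic one.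

Step 10
Reactants: 13 bis(triethylsilyl) ether of 12; 16 (E)-3-ethylidene-5-methylfuran-2(3H)-one
Product: 19 2-(tert-butyldimethylsilyloxy)-5-methylfuran-3-yl spiro-lactone, via lithium enolate 17 (not isolated), via lithium furanolate 18 (not isolated)
Conditions: L‑Selectride (1.05 equiv), THF, −78 °C; 16 (1.3 equiv), −78 °C; TBSOTf (1.5 equiv), −78 → −40 °C; pH 7 buffer
Reagents that add atoms: tert-butyldimethylsilyl triflate (CC(C)(C)[Si](C)(C)OS(=O)(=O)C(F)(F)F)
Why: Conjugate hydride reduction generates the tetrasubstituted lactone enolate regiospecifically, and its aromatisation‑driven Michael addition to the exocyclic β‑carbon of 16 should occur on the lactone face anti to the quaternary spiro carbon (setting the quaternary α‑carbon) through a lithium‑chelated eight‑membered transition state that keeps the furanone ring over the small methyl group rather than over the spiro ring (setting the CH(CH3) carbon), before O‑silylation traps the furanolate.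

Step 11
Reactants: 19 2-(tert-butyldimethylsilyloxy)-5-methylfuran-3-yl spiro-lactone
Product: 22 bis(triethylsilyl) ether of Chermebilaene B, via silyl (Z)-4-oxoenoate 20 (not isolated), via cage silyl ketene acetal 21 (not isolated)
Conditions: DMDO (1.1 equiv, acetone), CH2Cl2, −78 °C; evaporate; TMSOTf (0.2 equiv), 2,6‑di‑tert‑butyl‑4‑methylpyridine (0.1 equiv), 4 Å MS, CH2Cl2, −78 → −20 °C; sat. aq. NaHCO3
Reagents that add atoms: dimethyldioxirane (CC1(C)OO1)
Why: Proposed new method: DMDO delivers oxygen to the methyl‑bearing C‑5 of the 2‑silyloxyfuran (a known vinylogous Rubottom‑type oxidation) and the ring opens to silyl (Z)‑4‑oxoenoate 20; TMSOTf then silylates the ketone, the silyl ester carbonyl closes on it (5‑exo‑trig, γ‑lactone ring) to an O‑silylated 5‑silyloxybutenolide cation, the spiro‑γ‑lactone carbonyl oxygen adds to its β‑carbon (6‑endo‑trig, oxane ring), and the resulting spiro‑dioxacarbenium ion is captured by the neighbouring C–O–SiMe3 oxygen (cation–oxygen collapse, formally 5‑exo‑trig, closing the 1,3‑dioxolane last and returning TMSOTf), after which the bicarbonate quench protonates silyl ketene acetal 21. The closest known reaction types are ester‑carbonyl participation followed by oxygen capture in the oxetanyl or epoxy ester to bicyclic orthoester rearrangement, acyloxy participation giving glycosyl 1,2‑orthoesters, and TMSOTf‑catalysed ketalisation with silyl ethers; what is new is a silyl‑activated butenolide as the electrophile for the lactone oxygen. The OCH stereocentre is set by the tether, because only addition on the butenolide face that places the new C–O bond cis to the ketal C–O can be followed by dioxolane closure while the other adduct reverts by retro‑oxa‑Michael; the ketal centre, which epimerises by ring opening, is taken from the epimer that can close, the orthoester centre is dictated by the cis ring fusions, and the lactone α‑CH is protonated on the exo face since the lactone can only be cis‑fused. The step needs chemoselective oxidation of the silyloxyfuran (the only electron‑rich π‑system) and attack by the spiro‑γ‑lactone carbonyl rather than the δ‑lactone or silyl ether oxygens; a six‑membered transition state is open only to that carbonyl, and after oxygen transfer the change is a net isomerisation, so no water has to be removed.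

Step 12
Reactants: 22 bis(triethylsilyl) ether of Chermebilaene B
Product: 23 Chermebilaene B
Conditions: HF·pyridine, pyridine, THF, 0 → 23 °C
Reagents that add atoms: none
Why: Buffered fluoride cleavage of both triethylsilyl ethers should leave the caged orthoester, the acylal γ‑lactone and the δ‑lactone intact, and touches no stereocentre.

**Compound list**

1 | (R)-(−)-carvone, (5R)-2-methyl-5-(prop-1-en-2-yl)cyclohex-2-en-1-one | CC1=CC[C@@H](C(C)=C)CC1=O | starting material
2 | (5R)-5-(2-hydroxypropan-2-yl)-2-methylcyclohex-2-en-1-one | CC1=CC[C@@H](C(C)(C)O)CC1=O | intermediate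
3 | (1R,4S,5S)-4,7,7-trimethyl-6-oxabicyclo[3.2.1]octan-3-one (4‑methyl equatorial, cis to O‑6) | C[C@H]1[C@@H]2C[C@@H](C(C)(C)O2)CC1=O | intermediate
4 | (1R,2Z,4S,5S)-2-(hydroxymethylidene)-4,7,7-trimethyl-6-oxabicyclo[3.2.1]octan-3-one (enol of the 2‑formyl ketone) | C[C@H]1[C@@H]2C[C@@H](C(C)(C)O2)/C(=C/O)C1=O | intermediate
5 | methyl acrylate | C=CC(=O)OC | starting material
6 | methyl 3-(2-formyl-4,7,7-trimethyl-3-oxo-6-oxabicyclo[3.2.1]octan-2-yl)propanoate, formyl syn and propanoate chain anti to the ether bridge | C[C@H]1[C@@H]2C[C@@H](C(C)(C)O2)[C@](C=O)(CCC(=O)OC)C1=O | intermediate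
7 | hydroxy ester: the 2‑(hydroxymethyl) analogue of 6 | C[C@H]1[C@@H]2C[C@@H](C(C)(C)O2)[C@](CO)(CCC(=O)OC)C1=O | intermediate
8 | bridged keto spiro‑δ‑lactone: 3 with C‑2 spiro‑fused to C‑5 of a tetrahydropyran‑2‑one, lactone OCH2 syn to the ether bridge | C[C@H]1[C@@H]2C[C@@H](C(C)(C)O2)[C@]3(CCC(=O)OC3)C1=O | intermediate
9 | ethyl 2-(bromomethyl)acrylate | C=C(CBr)C(=O)OCC | starting material
10 | zinc alkoxide of the tertiary alcohol carrying the CH2C(=CH2)CO2Et chain | C[C@H]1[C@@H]2C[C@@H](C(C)(C)O2)[C@]3(CCC(=O)OC3)[C@]1(O[Zn]Br)CC(=C)C(=O)OCC | intermediate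
11 | bridged α‑methylene spiro‑γ‑lactone: ketone carbon of 8 now spiro C‑5 of a 3‑methyleneoxolan‑2‑one, lactone O syn to the ether bridge | C[C@H]1[C@@H]2C[C@@H](C(C)(C)O2)[C@]3(CCC(=O)OC3)[C@]14CC(=C)C(=O)O4 | intermediate
12 | dispiro diol: cyclohexane with secondary OH and 2‑hydroxypropan‑2‑yl, spiro‑δ‑lactone and spiro α‑methylene‑γ‑lactone on adjacent carbons | C[C@H]1[C@@H](O)C[C@@H](C(C)(C)O)[C@]2(CCC(=O)OC2)[C@]13CC(=C)C(=O)O3 | intermediate
13 | bis(triethylsilyl) ether of 12 | C[C@H]1[C@@H](O[Si](CC)(CC)CC)C[C@@H](C(C)(C)O[Si](CC)(CC)CC)[C@]2(CCC(=O)OC2)[C@]13CC(=C)C(=O)O3 | intermediate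
14 | α‑angelica lactone, 5-methylfuran-2(3H)-one | CC1=CCC(=O)O1 | starting material
15 | acetaldehyde | CC=O | starting material
16 | (E)-3-ethylidene-5-methylfuran-2(3H)-one | C/C=C1\C=C(C)OC1=O | intermediate
17 | lithium enolate of the α‑methyl spiro‑γ‑lactone | C[C@H]1[C@@H](O[Si](CC)(CC)CC)C[C@@H](C(C)(C)O[Si](CC)(CC)CC)[C@]2(CCC(=O)OC2)[C@]13CC(C)=C([O-])O3.[Li+] | intermediate
18 | lithium 5‑methylfuran‑2‑olate carrying the new quaternary and CH(CH3) centres at C‑3 | C[C@H]1[C@@H](O[Si](CC)(CC)CC)C[C@@H](C(C)(C)O[Si](CC)(CC)CC)[C@]2(CCC(=O)OC2)[C@]13C[C@](C)([C@@H](C)c4cc(C)oc4[O-])C(=O)O3.[Li+] | intermediate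
19 | spiro‑γ‑lactone whose α‑carbon bears methyl and a 1‑[2‑(tert‑butyldimethylsilyloxy)‑5‑methylfuran‑3‑yl]ethyl group | C[C@H]1[C@@H](O[Si](CC)(CC)CC)C[C@@H](C(C)(C)O[Si](CC)(CC)CC)[C@]2(CCC(=O)OC2)[C@]13C[C@](C)([C@@H](C)c4cc(C)oc4O[Si](C)(C)C(C)(C)C)C(=O)O3 | intermediate
20 | tert‑butyldimethylsilyl (Z)‑4‑oxopent‑2‑enoate, substituted at C‑2 by the lactone side chain | C[C@H]1[C@@H](O[Si](CC)(CC)CC)C[C@@H](C(C)(C)O[Si](CC)(CC)CC)[C@]2(CCC(=O)OC2)[C@]13C[C@](C)([C@@H](C)/C(=C/C(C)=O)C(=O)O[Si](C)(C)C(C)(C)C)C(=O)O3 | intermediate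
21 | caged orthoester with the γ‑lactone as its O‑TBS ketene acetal | C[C@H]1[C@@H](O[Si](CC)(CC)CC)C[C@@H](C(C)(C)O[Si](CC)(CC)CC)[C@]2(CCC(=O)OC2)[C@]12C[C@]1(C)[C@@H](C)C3=C(O[Si](C)(C)C(C)(C)C)O[C@@]4(C)O[C@@]1(O[C@@H]34)O2 | intermediate
22 | bis(triethylsilyl) ether of Chermebilaene B | C[C@H]1[C@@H](O[Si](CC)(CC)CC)C[C@@H](C(C)(C)O[Si](CC)(CC)CC)[C@]2(CCC(=O)OC2)[C@]12C[C@]1(C)[C@@H](C)[C@H]3C(=O)O[C@@]4(C)O[C@@]1(O[C@@H]34)O2 | intermediate
23 | Chermebilaene B | C[C@H]1[C@@H](O)C[C@@H](C(C)(C)O)[C@]2(CCC(=O)OC2)[C@]12C[C@]1(C)[C@@H](C)[C@H]3C(=O)O[C@@]4(C)O[C@@]1(O[C@@H]34)O2 | target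

**Summary**

Total step count: 12. Longest linear sequence: 11 (steps 1–8 and 10–12).

**Steps most likely to fail**

Step 11. The lactone carbonyl may be too weak a nucleophile for the silyl‑activated butenolide. Ionisation at the ketal carbon, E/Z isomerisation of the oxoenoate or oligomerisation through the silyl ketene acetal could then outrun cage closure, and adventitious TfOH could strip the TES ethers. The fallback sets out from 19 and comes back at 22, using a hemiacetal as the oxygen donor. DIBAL‑H (CH2Cl2, −78 °C) should reduce both lactones of 19 to the bis‑lactol F1. DMDO oxidation of the silyloxyfuran, then CSA in wet CH2Cl2, should let the spiro‑lactol hydroxyl add reversibly to the butenolide β‑carbon (acid‑catalysed hemiacetal oxa‑Michael addition) to give the bicyclic acetal F2. TEMPO/PhI(OAc)2 should restore the δ‑lactone in acetal F3. Ozone (EtOAc, −78 °C) should oxidise the acetal C–H to the ester, giving the hydroxy spiro‑γ‑lactone F4, the formal hydrate of 22. CSA with 4 Å MS in CH2Cl2 should then condense the lactone with the cis hemiketal/alcohol pair to the caged orthoester 22, the oxane closing first and the dioxolane last.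

Step 10. The Michael addition may show poor relative topicity, giving the epimer at the CH(CH3) carbon, and the furanolate may oligomerise the acceptor. The fallback sets out from 13 and comes back at 19, with the CH(CH3) centre under catalyst control. The L‑Selectride‑derived enolate is trapped with 2,2,2‑trifluoroethyl formate to give the α‑formyl‑α‑methyl spiro‑lactone F5, with the same facial preference but a small electrophile. Condensation of F5 with α‑angelica lactone 14 (Et3N) should give the (E)‑alkylidene furanone F6. Copper‑catalysed asymmetric conjugate addition of MeMgBr (CuBr·SMe2, Josiphos‑type ligand, enantiomer chosen for the required face), then TBSOTf trapping of the furanolate, should return 19.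

Step 7. The tertiary cation may undergo E1 elimination or hydride shift (epimerising the adjacent ring CH), the ether may re‑close on concentration, or the tertiary lactone C–O bond may ionise. The fallback sets out from 11 and comes back at 12, and avoids equilibrating acid. Me2BBr (CH2Cl2, −78 °C) should cleave the tertiary C–O bond to the tertiary bromide alcohol F7 after hydrolysis of the borinate. AgOTf with 2,6‑lutidine in wet acetone at 0 °C should then hydrolyse the bromide irreversibly to diol 12.

**Further compounds**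

F1 | step 11 | bis‑lactol of 19 (both lactone C=O reduced to CH–OH, anomer mixtures) | C[C@H]1[C@@H](O[Si](CC)(CC)CC)C[C@@H](C(C)(C)O[Si](CC)(CC)CC)[C@]2(CCC(O)OC2)[C@]13C[C@](C)([C@@H](C)c4cc(C)oc4O[Si](C)(C)C(C)(C)C)C(O)O3
F2 | step 11 | bicyclic acetal (spiro‑lactol oxygen bonded to the OCH carbon) with 5‑hydroxy‑5‑methyl‑γ‑lactone and δ‑lactol | C[C@H]1[C@@H](O[Si](CC)(CC)CC)C[C@@H](C(C)(C)O[Si](CC)(CC)CC)[C@]2(CCC(O)OC2)[C@]12C[C@]1(C)[C@@H](C)[C@H]3C(=O)OC(C)(O)[C@H]3O[C@@H]1O2
F3 | step 11 | bicyclic acetal F2 with the δ‑lactone restored | C[C@H]1[C@@H](O[Si](CC)(CC)CC)C[C@@H](C(C)(C)O[Si](CC)(CC)CC)[C@]2(CCC(=O)OC2)[C@]12C[C@]1(C)[C@@H](C)[C@H]3C(=O)OC(C)(O)[C@H]3O[C@@H]1O2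
F4 | step 11 | hydroxy spiro‑γ‑lactone carrying the 4,5‑dihydroxy‑5‑methyl‑γ‑lactone (formal hydrate of 22) | C[C@H]1[C@@H](O[Si](CC)(CC)CC)C[C@@H](C(C)(C)O[Si](CC)(CC)CC)[C@]2(CCC(=O)OC2)[C@]13C[C@](C)([C@@H](C)[C@H]4C(=O)OC(C)(O)[C@H]4O)C(=O)O3
F5 | step 10 | α‑formyl‑α‑methyl spiro‑γ‑lactone | C[C@H]1[C@@H](O[Si](CC)(CC)CC)C[C@@H](C(C)(C)O[Si](CC)(CC)CC)[C@]2(CCC(=O)OC2)[C@]13C[C@](C)(C=O)C(=O)O3
F6 | step 10 | (E)‑3‑alkylidene‑5‑methylfuran‑2(3H)‑one from F5 and 14 | C[C@H]1[C@@H](O[Si](CC)(CC)CC)C[C@@H](C(C)(C)O[Si](CC)(CC)CC)[C@]2(CCC(=O)OC2)[C@]13C[C@](C)(/C=C4\C=C(C)OC4=O)C(=O)O3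
F7 | step 7 | tertiary bromide alcohol (2‑bromopropan‑2‑yl in place of 2‑hydroxypropan‑2‑yl in 12) | C[C@H]1[C@@H](O)C[C@@H](C(C)(C)Br)[C@]2(CCC(=O)OC2)[C@]13CC(=C)C(=O)O3
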